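**Retrosynthetic overview** (ring numbering used throughout: C1 = alkylidene carbon, C2 = CH carrying the hydroxypropyl arm, C3 = quaternary carbon, C4 = carbinol carbon, C5 and C6 = ring CH2)
- Late stage: the enal comes from an allylic alcohol (MnO2), the epoxy alcohol from a hydroxyl-directed epoxidation, C4–Me/OH from methylcerium addition to a C4 ketone, and the C3 side chain and C3 methyl from two alkylations of a β-keto sulfone dianion.
- The only ring is closed by a one-flask [3+3] annulation that forms C1–C2 and C4–C5: rhodium-catalysed asymmetric conjugate alkenylation of an enoate, then sulfone–ester Claisen closure.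
- Enabling feature: C2 and C4 are 1,3-related through C3, exactly as the β-carbon and acyl carbon of an α,β-unsaturated ester (a 1,3-dielectrophile). C1 and C5 are 1,3-related through C6, matched by an alkenylboron carbon and an α-sulfonyl carbon (a 1,3-dinucleophile). The sulfonyl group is a temporary activating group, removed in step 17.
- C2 is set by the catalyst; C3 and C4 are relayed from it by substrate control. The exocyclic Z-alkene geometry is fixed earlier, in a stereodefined enol triflate; the side chain is built by iterative zirconium-catalysed carboalumination.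

Key step: step 7

Remarks (assumptions): potassium 3-methoxy-2-methyl-3-oxopropanoate, 4-[(tert-butyldimethylsilyl)oxy]butanal and allenylboronic acid pinacol ester are taken as purchasable. The ligand enantiomers in steps 7 and 9 are assigned by analogy with the established models and would be exchanged for their antipodes if a first run showed the opposite sense.

**Fragment A (alkenylboronate)**

Step 1
Reactants: 1 3-(phenylsulfonyl)propanoic acid
Product: 3 methyl 2-methyl-3-oxo-5-(phenylsulfonyl)pentanoate, via acyl imidazole 2 (not isolated)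
Conditions: 1,1'-carbonyldiimidazole, THF, rt; then KO2CCH(Me)CO2Me, MgCl2, Et3N, MeCN, rt; aq HCl
Reagents that add atoms: potassium 3-methoxy-2-methyl-3-oxopropanoate, COC(=O)C(C)C(=O)[O-].[K+]
Why: Masamune–Brooks C-acylation of the magnesium malonate half-ester by the acyl imidazole with loss of CO2 should give the β-keto ester under near-neutral chelate conditions that spare the β-sulfonyl unit from elimination.

Step 2
Reactants: 3 methyl 2-methyl-3-oxo-5-(phenylsulfonyl)pentanoate
Product: 4 methyl (2Z)-2-methyl-5-(phenylsulfonyl)-3-{[(trifluoromethyl)sulfonyl]oxy}pent-2-enoate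
Conditions: sat. aq LiOH, Tf2O, toluene, 5 °C
Reagents that add atoms: trifluoromethanesulfonic anhydride, O=S(=O)(OS(=O)(=O)C(F)(F)F)C(F)(F)F
Why: O-sulfonylation of the chelated lithium Z-enolate (Frantz-type stereoselective enol triflate synthesis) should place OTf cis to the ester, the geometry that later becomes "CHO cis to ring C2".

Step 3
Reactants: 4 methyl (2Z)-2-methyl-5-(phenylsulfonyl)-3-{[(trifluoromethyl)sulfonyl]oxy}pent-2-enoate
Product: 5 (2Z)-1-hydroxy-2-methyl-5-(phenylsulfonyl)pent-2-en-3-yl trifluoromethanesulfonate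
Conditions: i-Bu2AlH (2.5 equiv), CH2Cl2, −78 °C; Rochelle salt
Reagents that add atoms: none
Why: DIBAL 1,2-reduction of the conjugated methyl ester to the allylic alcohol should leave the vinyl triflate and the sulfone untouched at low temperature.

Step 4
Reactants: 5 (2Z)-1-hydroxy-2-methyl-5-(phenylsulfonyl)pent-2-en-3-yl trifluoromethanesulfonate
Product: 6 (2Z)-1-[(tert-butyldimethylsilyl)oxy]-2-methyl-5-(phenylsulfonyl)pent-2-en-3-yl trifluoromethanesulfonate
Conditions: TBSCl, imidazole, CH2Cl2, 0 °C to rt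
Reagents that add atoms: tert-butyldimethylsilyl chloride, CC(C)(C)[Si](C)(C)Cl
Why: Standard silylation of a primary allylic alcohol; keeping this carbon at the alcohol oxidation level avoids vinylogous enolisation in the later base steps.

Step 5
Reactants: 6 (2Z)-1-[(tert-butyldimethylsilyl)oxy]-2-methyl-5-(phenylsulfonyl)pent-2-en-3-yl trifluoromethanesulfonate
Product: 7 tert-butyldimethyl{[(2E)-2-methyl-5-(phenylsulfonyl)-3-(4,4,5,5-tetramethyl-1,3,2-dioxaborolan-2-yl)pent-2-en-1-yl]oxy}silane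
Conditions: PdCl2(PPh3)2 (3 mol %), PPh3, B2pin2, KOPh, toluene, 50 °C
Reagents that add atoms: bis(pinacolato)diboron, CC1(C)OB(OC1(C)C)B1OC(C)(C)C(C)(C)O1
Why: Miyaura borylation of an alkenyl triflate proceeds with retention of alkene geometry, so boron should end cis to CH2OTBS.

**Fragment B (enoate)**

Step 6
Reactants: 8 4-[(tert-butyldimethylsilyl)oxy]butanal
Product: 9 methyl (2E)-6-[(tert-butyldimethylsilyl)oxy]hex-2-enoate
Conditions: Ph3P=CHCO2Me, CH2Cl2, rt
Reagents that add atoms: methyl (triphenylphosphoranylidene)acetate, COC(=O)C=P(c1ccccc1)(c1ccccc1)c1ccccc1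
Why: Wittig olefination with a stabilised ylide should give the E-enoate.

**Key annulation and ring elaboration**

Step 7
Reactants: 7 tert-butyldimethyl{[(2E)-2-methyl-5-(phenylsulfonyl)-3-(4,4,5,5-tetramethyl-1,3,2-dioxaborolan-2-yl)pent-2-en-1-yl]oxy}silane; 9 methyl (2E)-6-[(tert-butyldimethylsilyl)oxy]hex-2-enoate
Product: 11 (4Z,5S)-4-{1-[(tert-butyldimethylsilyl)oxy]propan-2-ylidene}-5-{3-[(tert-butyldimethylsilyl)oxy]propyl}-2-(phenylsulfonyl)cyclohexan-1-one (C2 epimers and enol), via conjugate adduct 10 (not isolated)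
Conditions: [Rh(OH)(C8H12)]2 (3 mol %; C8H12 = cycloocta-1,5-diene), (R)-BINAP, dioxane/H2O 10:1, 60 °C; volatiles removed, then KOt-Bu (3.5 equiv), THF, 0 °C to rt, same flask; aq NH4Cl
Reagents that add atoms: none
Why: The hydroxorhodium–BINAP complex transmetalates with the alkenylboronate with retention of geometry, the enoate inserts into the alkenyl–Rh bond, and water protonates the oxa-π-allyl rhodium to give ester 10; tert-butoxide then reversibly forms the α-sulfonyl carbanion, which attacks the ester carbonyl and is drained by irreversible deprotonation of the β-keto sulfone. The closest known reaction types are the Hayashi–Miyaura asymmetric 1,4-addition of alkenylboron reagents to enoates and the intramolecular sulfone–ester Claisen (Dieckmann-type) condensation; together they form a [3+3] annulation of the Michael–Claisen kind. The single ring closes by 6-exo-trig attack of the carbanion (future C5) on the ester carbon (future C4), after the intermolecular C1–C2 bond is in place. The only lasting new stereocentre, ring C2, is set by catalyst control of the enoate face (S in 10 and 11, which becomes R in the target once C3 is quaternary); the sulfonyl-bearing carbon is stereochemically irrelevant because the sulfone is removed later. The Z-alkylidene geometry is carried over unchanged from boronate 7. The step needs 1,4-addition to outrun protodeboronation, which excess boronate and the hydroxo precatalyst should secure, and a single Claisen mode, which is guaranteed because a sulfone cannot act as the acyl acceptor.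

Step 8
Reactants: 11 (4Z,5S)-4-{1-[(tert-butyldimethylsilyl)oxy]propan-2-ylidene}-5-{3-[(tert-butyldimethylsilyl)oxy]propyl}-2-(phenylsulfonyl)cyclohexan-1-one
Product: 12 (4Z,5S)-4-{1-[(tert-butyldimethylsilyl)oxy]propan-2-ylidene}-5-{3-[(tert-butyldimethylsilyl)oxy]propyl}-6-methyl-2-(phenylsulfonyl)cyclohexan-1-one (mixture at C2 and C6)
Conditions: LiN(i-Pr)2 (2.2 equiv), THF, −78 to 0 °C; MeI, −78 °C
Reagents that add atoms: iodomethane, CI
Why: The dianion of a β-keto sulfone alkylates at its more basic α' terminus (Weiler-type dianion alkylation), the sulfonyl-stabilised site being blocked as the monoanion; the configuration of the new methine is irrelevant because it is enolised again in step 16.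

**Side chain**

Step 9
Reactants: 13 3-methylbut-2-enal
Product: 14 (4S)-6-methylhept-5-en-1-yn-4-ol
Conditions: allenylboronic acid pinacol ester, (S)-TRIP phosphoric acid (5 mol %), 4 Å MS, toluene, 0 °C
Reagents that add atoms: allenylboronic acid pinacol ester, C=C=CB1OC(C)(C)C(C)(C)O1
Why: Chiral phosphoric acid-catalysed propargylation of the aldehyde by the allenylboronate through a closed six-membered transition state; the catalyst controls the carbinol stereocentre.

Step 10
Reactants: 14 (4S)-6-methylhept-5-en-1-yn-4-ol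
Product: 15 triethyl{[(4S)-6-methylhept-5-en-1-yn-4-yl]oxy}silane
Conditions: TESCl, imidazole, CH2Cl2, 0 °C
Reagents that add atoms: chlorotriethylsilane, CC[Si](Cl)(CC)CC
Why: Standard silylation; the TES ether is chosen because it can later be removed in the presence of the two primary TBS ethers.

Step 11
Reactants: 15 triethyl{[(4S)-6-methylhept-5-en-1-yn-4-yl]oxy}silane
Product: 17 (3E,6S)-4,8-dimethyl-6-[(triethylsilyl)oxy]nona-3,7-dien-1-ol, via alkenylalane 16 (not isolated)
Conditions: AlMe3, (C5H5)2ZrCl2 (25 mol %), CH2Cl2, 0 °C to rt; n-BuLi, −78 °C; ethylene oxide, −78 to 0 °C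
Reagents that add atoms: trimethylaluminium, C[Al](C)C; ethylene oxide, C1CO1
Why: Negishi zirconium-catalysed syn-carboalumination puts methyl on the internal and aluminium on the terminal alkyne carbon, and the derived alanate opens oxirane with retention, giving the E-trisubstituted homoallylic alcohol.

Step 12
Reactants: 17 (3E,6S)-4,8-dimethyl-6-[(triethylsilyl)oxy]nona-3,7-dien-1-ol
Product: 18 {[(4S,6E)-9-iodo-2,6-dimethylnona-2,6-dien-4-yl]oxy}triethylsilane
Conditions: I2, PPh3, imidazole, CH2Cl2, 0 °C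
Reagents that add atoms: iodine, II
Why: Appel-type (Garegg–Samuelsson) conversion of a primary alcohol to the iodide under neutral conditions.

Step 13
Reactants: 18 {[(4S,6E)-9-iodo-2,6-dimethylnona-2,6-dien-4-yl]oxy}triethylsilane
Product: 19 (5E,8S)-6,10-dimethyl-8-[(triethylsilyl)oxy]undeca-5,9-dien-1-yne
Conditions: lithium acetylide–ethylenediamine, DMSO, 10 °C to rt
Reagents that add atoms: lithium acetylide–ethylenediamine complex, [Li]C#C.NCCN
Why: SN2 alkylation of acetylide by an unhindered primary iodide in a dipolar aprotic solvent.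

Step 14
Reactants: 19 (5E,8S)-6,10-dimethyl-8-[(triethylsilyl)oxy]undeca-5,9-dien-1-yne
Product: 21 (3E,7E,10S)-4,8,12-trimethyl-10-[(triethylsilyl)oxy]trideca-3,7,11-trien-1-ol, via alkenylalane 20 (not isolated)
Conditions: AlMe3, (C5H5)2ZrCl2 (25 mol %), CH2Cl2, 0 °C to rt; n-BuLi, −78 °C; ethylene oxide, −78 to 0 °C
Reagents that add atoms: trimethylaluminium, C[Al](C)C; ethylene oxide, C1CO1
Why: Second Negishi carboalumination and oxirane opening, again stereospecifically syn, should install the second E-trisubstituted alkene.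

Step 15
Reactants: 21 (3E,7E,10S)-4,8,12-trimethyl-10-[(triethylsilyl)oxy]trideca-3,7,11-trien-1-ol
Product: 22 {[(4S,6E,10E)-13-iodo-2,6,10-trimethyltrideca-2,6,10-trien-4-yl]oxy}triethylsilane
Conditions: I2, PPh3, imidazole, CH2Cl2, 0 °C
Reagents that add atoms: iodine, II
Why: Appel-type iodination of the primary homoallylic alcohol.

**Fragment union and end game**

Step 16
Reactants: 12 (4Z,5S)-4-{1-[(tert-butyldimethylsilyl)oxy]propan-2-ylidene}-5-{3-[(tert-butyldimethylsilyl)oxy]propyl}-6-methyl-2-(phenylsulfonyl)cyclohexan-1-one; 22 {[(4S,6E,10E)-13-iodo-2,6,10-trimethyltrideca-2,6,10-trien-4-yl]oxy}triethylsilane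
Product: 23 (4Z,5R,6S)-4-{1-[(tert-butyldimethylsilyl)oxy]propan-2-ylidene}-5-{3-[(tert-butyldimethylsilyl)oxy]propyl}-6-methyl-2-(phenylsulfonyl)-6-{(3E,7E,10S)-4,8,12-trimethyl-10-[(triethylsilyl)oxy]trideca-3,7,11-trien-1-yl}cyclohexan-1-one (C2 epimers)
Conditions: LiN(i-Pr)2 (2.3 equiv), THF/DMPU, −78 to −20 °C; 22, −20 to 0 °C
Reagents that add atoms: none
Why: Dianion alkylation at the only free α' carbon creates quaternary ring C3; the neighbouring C2 arm is held pseudoaxial by allylic strain with the cis CH2OTBS of the alkylidene and with the enolate methyl, so the iodide should approach the opposite face and the chain should end trans to the arm.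

Step 17
Reactants: 23 (C2 epimers of the alkylated β-keto sulfone)
Product: 24 (2S,3R,4Z)-4-{1-[(tert-butyldimethylsilyl)oxy]propan-2-ylidene}-3-{3-[(tert-butyldimethylsilyl)oxy]propyl}-2-methyl-2-{(3E,7E,10S)-4,8,12-trimethyl-10-[(triethylsilyl)oxy]trideca-3,7,11-trien-1-yl}cyclohexan-1-one
Conditions: SmI2 (2.5 equiv), THF/MeOH, −78 °C
Reagents that add atoms: none
Why: Reductive desulfonylation of an α-sulfonyl ketone by single-electron transfer (C–S cleavage, then enolate protonation) is fast at −78 °C and should leave silyl ethers and alkenes alone.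

Step 18
Reactants: 24 (ring ketone)
Product: 25 (1S,2S,3R,4Z)-4-{1-[(tert-butyldimethylsilyl)oxy]propan-2-ylidene}-3-{3-[(tert-butyldimethylsilyl)oxy]propyl}-1,2-dimethyl-2-{(3E,7E,10S)-4,8,12-trimethyl-10-[(triethylsilyl)oxy]trideca-3,7,11-trien-1-yl}cyclohexan-1-ol
Conditions: MeLi, CeCl3, THF, −78 °C
Reagents that add atoms: methyllithium (used as MeCeCl2), [Li]C
Why: Imamoto organocerium 1,2-addition to a hindered, enolisable ketone; the pseudoaxial ring-C2 arm blocks the syn-axial trajectory, so methyl should enter from the face of the C3 chain and leave OH cis to the arm.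

Step 19
Reactants: 25 (tertiary alcohol, TES and two TBS ethers)
Product: 26 (1S,2S,3R,4Z)-4-{1-[(tert-butyldimethylsilyl)oxy]propan-2-ylidene}-3-{3-[(tert-butyldimethylsilyl)oxy]propyl}-2-[(3E,7E,10S)-10-hydroxy-4,8,12-trimethyltrideca-3,7,11-trien-1-yl]-1,2-dimethylcyclohexan-1-ol
Conditions: PPTS (cat.), MeOH/CH2Cl2, 0 °C
Reagents that add atoms: none
Why: Mild acid methanolysis cleaves a triethylsilyl ether much faster than primary tert-butyldimethylsilyl ethers.

Step 20
Reactants: 26 (side-chain allylic alcohol)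
Product: 27 (1S,2S,3R,4Z)-4-{1-[(tert-butyldimethylsilyl)oxy]propan-2-ylidene}-3-{3-[(tert-butyldimethylsilyl)oxy]propyl}-2-{(3E,7E,10S)-10-[(2R)-3,3-dimethyloxiran-2-yl]-10-hydroxy-4,8-dimethyldeca-3,7-dien-1-yl}-1,2-dimethylcyclohexan-1-ol
Conditions: VO(C5H7O2)2 (vanadyl acetylacetonate, 5 mol %), t-BuOOH (1.2 equiv), CH2Cl2, 0 °C
Reagents that add atoms: tert-butyl hydroperoxide, CC(C)(C)OO
Why: Hydroxyl-directed vanadium-catalysed epoxidation touches only the allylic-alcohol alkene; allylic 1,3-strain from the cis-methyl puts the carbinol H in the alkene plane, so oxygen is delivered syn to OH and should give the threo (10S, oxirane 2R) epoxy alcohol.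

Step 21
Reactants: 27 (bis-TBS epoxy alcohol)
Product: 28 (1S,2S,3R,4Z)-2-{(3E,7E,10S)-10-[(2R)-3,3-dimethyloxiran-2-yl]-10-hydroxy-4,8-dimethyldeca-3,7-dien-1-yl}-4-(1-hydroxypropan-2-ylidene)-3-(3-hydroxypropyl)-1,2-dimethylcyclohexan-1-ol
Conditions: Bu4NF, THF, 0 °C to rt; aq NH4Cl
Reagents that add atoms: none
Why: Fluoride-induced cleavage of both primary silyl ethers; the trisubstituted epoxide is inert to fluoride.

Step 22
Reactants: 28 (tetraol)
Product: 29 (2Z)-2-[(2R,3S,4S)-3-{(3E,7E,10S)-10-[(2R)-3,3-dimethyloxiran-2-yl]-10-hydroxy-4,8-dimethyldeca-3,7-dien-1-yl}-4-hydroxy-2-(3-hydroxypropyl)-3,4-dimethylcyclohexylidene]propanal (CNP0161066.1)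
Conditions: MnO2 (excess), CH2Cl2, rt
Reagents that add atoms: none
Why: Manganese dioxide oxidises only the allylic primary alcohol to the enal; the saturated primary, the epoxy-carbinol secondary and the tertiary hydroxyl groups are not allylic and should remain.

**Compound list**
1 | 3-(phenylsulfonyl)propanoic acid | OC(=O)CCS(=O)(=O)c1ccccc1 | starting material
2 | 1-[3-(phenylsulfonyl)propanoyl]-1H-imidazole | O=C(CCS(=O)(=O)c1ccccc1)n1ccnc1 | intermediate
3 | methyl 2-methyl-3-oxo-5-(phenylsulfonyl)pentanoate | COC(=O)C(C)C(=O)CCS(=O)(=O)c1ccccc1 | intermediate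
4 | methyl (2Z)-2-methyl-5-(phenylsulfonyl)-3-{[(trifluoromethyl)sulfonyl]oxy}pent-2-enoate | COC(=O)/C(C)=C(\OS(=O)(=O)C(F)(F)F)CCS(=O)(=O)c1ccccc1 | intermediate
5 | (2Z)-1-hydroxy-2-methyl-5-(phenylsulfonyl)pent-2-en-3-yl trifluoromethanesulfonate | OC/C(C)=C(\OS(=O)(=O)C(F)(F)F)CCS(=O)(=O)c1ccccc1 | intermediate
6 | (2Z)-1-[(tert-butyldimethylsilyl)oxy]-2-methyl-5-(phenylsulfonyl)pent-2-en-3-yl trifluoromethanesulfonate | CC(C)(C)[Si](C)(C)OC/C(C)=C(\OS(=O)(=O)C(F)(F)F)CCS(=O)(=O)c1ccccc1 | intermediate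
7 | tert-butyldimethyl{[(2E)-2-methyl-5-(phenylsulfonyl)-3-(4,4,5,5-tetramethyl-1,3,2-dioxaborolan-2-yl)pent-2-en-1-yl]oxy}silane | CC(C)(C)[Si](C)(C)OC/C(C)=C(\B1OC(C)(C)C(C)(C)O1)CCS(=O)(=O)c1ccccc1 | intermediate
8 | 4-[(tert-butyldimethylsilyl)oxy]butanal | CC(C)(C)[Si](C)(C)OCCCC=O | starting material
9 | methyl (2E)-6-[(tert-butyldimethylsilyl)oxy]hex-2-enoate | COC(=O)/C=C/CCCO[Si](C)(C)C(C)(C)C | intermediate
10 | methyl (3S)-6-[(tert-butyldimethylsilyl)oxy]-3-{(2Z)-1-[(tert-butyldimethylsilyl)oxy]-2-methyl-5-(phenylsulfonyl)pent-2-en-3-yl}hexanoate | COC(=O)C[C@@H](/C(CCS(=O)(=O)c1ccccc1)=C(/C)CO[Si](C)(C)C(C)(C)C)CCCO[Si](C)(C)C(C)(C)C | intermediate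
11 | (4Z,5S)-4-{1-[(tert-butyldimethylsilyl)oxy]propan-2-ylidene}-5-{3-[(tert-butyldimethylsilyl)oxy]propyl}-2-(phenylsulfonyl)cyclohexan-1-one | C/C(CO[Si](C)(C)C(C)(C)C)=C1\CC(S(=O)(=O)c2ccccc2)C(=O)C[C@@H]1CCCO[Si](C)(C)C(C)(C)C | intermediate
12 | (4Z,5S)-4-{1-[(tert-butyldimethylsilyl)oxy]propan-2-ylidene}-5-{3-[(tert-butyldimethylsilyl)oxy]propyl}-6-methyl-2-(phenylsulfonyl)cyclohexan-1-one | C/C(CO[Si](C)(C)C(C)(C)C)=C1\CC(S(=O)(=O)c2ccccc2)C(=O)C(C)[C@@H]1CCCO[Si](C)(C)C(C)(C)C | intermediate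
13 | 3-methylbut-2-enal | CC(C)=CC=O | starting material
14 | (4S)-6-methylhept-5-en-1-yn-4-ol | C#CC[C@H](O)C=C(C)C | intermediate
15 | triethyl{[(4S)-6-methylhept-5-en-1-yn-4-yl]oxy}silane | C#CC[C@H](O[Si](CC)(CC)CC)C=C(C)C | intermediate
16 | dimethyl{(1E,4S)-2,6-dimethyl-4-[(triethylsilyl)oxy]hepta-1,5-dien-1-yl}alane | C[Al](C)/C=C(\C)C[C@H](O[Si](CC)(CC)CC)C=C(C)C | intermediate
17 | (3E,6S)-4,8-dimethyl-6-[(triethylsilyl)oxy]nona-3,7-dien-1-ol | OCC/C=C(\C)C[C@H](O[Si](CC)(CC)CC)C=C(C)C | intermediate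
18 | {[(4S,6E)-9-iodo-2,6-dimethylnona-2,6-dien-4-yl]oxy}triethylsilane | ICC/C=C(\C)C[C@H](O[Si](CC)(CC)CC)C=C(C)C | intermediate
19 | (5E,8S)-6,10-dimethyl-8-[(triethylsilyl)oxy]undeca-5,9-dien-1-yne | C#CCC/C=C(\C)C[C@H](O[Si](CC)(CC)CC)C=C(C)C | intermediate
20 | dimethyl{(1E,5E,8S)-2,6,10-trimethyl-8-[(triethylsilyl)oxy]undeca-1,5,9-trien-1-yl}alane | C[Al](C)/C=C(\C)CC/C=C(\C)C[C@H](O[Si](CC)(CC)CC)C=C(C)C | intermediate
21 | (3E,7E,10S)-4,8,12-trimethyl-10-[(triethylsilyl)oxy]trideca-3,7,11-trien-1-ol | OCC/C=C(\C)CC/C=C(\C)C[C@H](O[Si](CC)(CC)CC)C=C(C)C | intermediate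
22 | {[(4S,6E,10E)-13-iodo-2,6,10-trimethyltrideca-2,6,10-trien-4-yl]oxy}triethylsilane | ICC/C=C(\C)CC/C=C(\C)C[C@H](O[Si](CC)(CC)CC)C=C(C)C | intermediate
23 | (4Z,5R,6S)-4-{1-[(tert-butyldimethylsilyl)oxy]propan-2-ylidene}-5-{3-[(tert-butyldimethylsilyl)oxy]propyl}-6-methyl-2-(phenylsulfonyl)-6-{(3E,7E,10S)-4,8,12-trimethyl-10-[(triethylsilyl)oxy]trideca-3,7,11-trien-1-yl}cyclohexan-1-one | C/C(CO[Si](C)(C)C(C)(C)C)=C1\CC(S(=O)(=O)c2ccccc2)C(=O)[C@@](C)(CC/C=C(\C)CC/C=C(\C)C[C@H](O[Si](CC)(CC)CC)C=C(C)C)[C@@H]1CCCO[Si](C)(C)C(C)(C)C | intermediate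
24 | (2S,3R,4Z)-4-{1-[(tert-butyldimethylsilyl)oxy]propan-2-ylidene}-3-{3-[(tert-butyldimethylsilyl)oxy]propyl}-2-methyl-2-{(3E,7E,10S)-4,8,12-trimethyl-10-[(triethylsilyl)oxy]trideca-3,7,11-trien-1-yl}cyclohexan-1-one | C/C(CO[Si](C)(C)C(C)(C)C)=C1\CCC(=O)[C@@](C)(CC/C=C(\C)CC/C=C(\C)C[C@H](O[Si](CC)(CC)CC)C=C(C)C)[C@@H]1CCCO[Si](C)(C)C(C)(C)C | intermediate
25 | (1S,2S,3R,4Z)-4-{1-[(tert-butyldimethylsilyl)oxy]propan-2-ylidene}-3-{3-[(tert-butyldimethylsilyl)oxy]propyl}-1,2-dimethyl-2-{(3E,7E,10S)-4,8,12-trimethyl-10-[(triethylsilyl)oxy]trideca-3,7,11-trien-1-yl}cyclohexan-1-ol | C/C(CO[Si](C)(C)C(C)(C)C)=C1\CC[C@](C)(O)[C@@](C)(CC/C=C(\C)CC/C=C(\C)C[C@H](O[Si](CC)(CC)CC)C=C(C)C)[C@@H]1CCCO[Si](C)(C)C(C)(C)C | intermediate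
26 | (1S,2S,3R,4Z)-4-{1-[(tert-butyldimethylsilyl)oxy]propan-2-ylidene}-3-{3-[(tert-butyldimethylsilyl)oxy]propyl}-2-[(3E,7E,10S)-10-hydroxy-4,8,12-trimethyltrideca-3,7,11-trien-1-yl]-1,2-dimethylcyclohexan-1-ol | C/C(CO[Si](C)(C)C(C)(C)C)=C1\CC[C@](C)(O)[C@@](C)(CC/C=C(\C)CC/C=C(\C)C[C@H](O)C=C(C)C)[C@@H]1CCCO[Si](C)(C)C(C)(C)C | intermediate
27 | (1S,2S,3R,4Z)-4-{1-[(tert-butyldimethylsilyl)oxy]propan-2-ylidene}-3-{3-[(tert-butyldimethylsilyl)oxy]propyl}-2-{(3E,7E,10S)-10-[(2R)-3,3-dimethyloxiran-2-yl]-10-hydroxy-4,8-dimethyldeca-3,7-dien-1-yl}-1,2-dimethylcyclohexan-1-ol | C/C(CO[Si](C)(C)C(C)(C)C)=C1\CC[C@](C)(O)[C@@](C)(CC/C=C(\C)CC/C=C(\C)C[C@H](O)[C@H]2OC2(C)C)[C@@H]1CCCO[Si](C)(C)C(C)(C)C | intermediate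
28 | (1S,2S,3R,4Z)-2-{(3E,7E,10S)-10-[(2R)-3,3-dimethyloxiran-2-yl]-10-hydroxy-4,8-dimethyldeca-3,7-dien-1-yl}-4-(1-hydroxypropan-2-ylidene)-3-(3-hydroxypropyl)-1,2-dimethylcyclohexan-1-ol | C/C(CO)=C1\CC[C@](C)(O)[C@@](C)(CC/C=C(\C)CC/C=C(\C)C[C@H](O)[C@H]2OC2(C)C)[C@@H]1CCCO | intermediate
29 | (2Z)-2-[(2R,3S,4S)-3-{(3E,7E,10S)-10-[(2R)-3,3-dimethyloxiran-2-yl]-10-hydroxy-4,8-dimethyldeca-3,7-dien-1-yl}-4-hydroxy-2-(3-hydroxypropyl)-3,4-dimethylcyclohexylidene]propanal | C/C(C=O)=C1\CC[C@](C)(O)[C@@](C)(CC/C=C(\C)CC/C=C(\C)C[C@H](O)[C@H]2OC2(C)C)[C@@H]1CCCO | target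

**Step count:** 22 steps in total. Longest linear sequence: 14 steps (steps 9–15 then 16–22; equally steps 1–5, 7, 8 then 16–22).

**Steps most likely to fail**

1. Step 7. The fully substituted alkenyl group may transmetalate and insert slowly, so that protodeboronation, low conversion or eroded enantioselectivity take over. Fallback, setting out from 8 and 7 and returning at 10: Roskamp homologation of aldehyde 8 with methyl diazoacetate and SnCl2 would give methyl 6-[(tert-butyldimethylsilyl)oxy]-3-oxohexanoate F1. Z-selective enol triflation (aq LiOH, Tf2O) would give methyl (2Z)-6-[(tert-butyldimethylsilyl)oxy]-3-{[(trifluoromethyl)sulfonyl]oxy}hex-2-enoate F2. Suzuki–Miyaura coupling of F2 with boronate 7 (Pd(PPh3)4, K3PO4), with retention at both alkenes, would give the dienoate methyl (2Z,4Z)-6-[(tert-butyldimethylsilyl)oxy]-4-{2-(phenylsulfonyl)ethyl}-5-methyl-3-{3-[(tert-butyldimethylsilyl)oxy]propyl}hexa-2,4-dienoate F3. Copper hydride-catalysed asymmetric 1,4-reduction (CuCl, NaOt-Bu, p-Tol-BINAP, polymethylhydrosiloxane) would then set the same stereocentre and deliver 10, which is closed to 11 with KOt-Bu as in step 7.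

2. Step 16. Building the quaternary centre with an unactivated primary iodide may suffer from slow C-alkylation, O-alkylation or insufficient facial discrimination. Fallback, setting out from 12 and returning at 24: SmI2 desulfonylation of 12 would give (3S,4Z)-4-{1-[(tert-butyldimethylsilyl)oxy]propan-2-ylidene}-3-{3-[(tert-butyldimethylsilyl)oxy]propyl}-2-methylcyclohexan-1-one F4. Thermodynamic silylation (TMSCl, Et3N, NaI, MeCN) would give the more substituted trimethylsilyl enol ether F5. The regiodefined lithium enolate released with MeLi would be alkylated with iodide 22 in THF/HMPA, anti to the arm, to give 24 directly.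

3. Step 18. Methyl addition may show poor facial selectivity, because the axial C3 chain and the axial C2 arm shield opposite faces of the ketone. Fallback, setting out from 24 and returning at 25: Corey–Chaykovsky reaction with dimethylsulfoxonium methylide (trimethylsulfoxonium iodide, NaH, DMSO), in which reversible betaine formation should place the new CH2 equatorial, would give the spiro-epoxide F6. Regioselective hydride opening at the CH2 terminus with LiEt3BH would give 25.

Further compounds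
F1 | step 7 | methyl 6-[(tert-butyldimethylsilyl)oxy]-3-oxohexanoate | COC(=O)CC(=O)CCCO[Si](C)(C)C(C)(C)C
F2 | step 7 | methyl (2Z)-6-[(tert-butyldimethylsilyl)oxy]-3-{[(trifluoromethyl)sulfonyl]oxy}hex-2-enoate | COC(=O)/C=C(\OS(=O)(=O)C(F)(F)F)CCCO[Si](C)(C)C(C)(C)C
F3 | step 7 | methyl (2Z,4Z)-dienoate from coupling of F2 with 7 | COC(=O)/C=C(\C(CCS(=O)(=O)c1ccccc1)=C(\C)CO[Si](C)(C)C(C)(C)C)CCCO[Si](C)(C)C(C)(C)C
F4 | step 16 | (3S,4Z)-4-{1-[(tert-butyldimethylsilyl)oxy]propan-2-ylidene}-3-{3-[(tert-butyldimethylsilyl)oxy]propyl}-2-methylcyclohexan-1-one | C/C(CO[Si](C)(C)C(C)(C)C)=C1\CCC(=O)C(C)[C@@H]1CCCO[Si](C)(C)C(C)(C)C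
F5 | step 16 | trimethylsilyl enol ether of F4 (ring C3=C4 enol ether, more substituted) | C/C(CO[Si](C)(C)C(C)(C)C)=C1\CCC(O[Si](C)(C)C)=C(C)[C@@H]1CCCO[Si](C)(C)C(C)(C)C
F6 | step 18 | spiro-epoxide of ketone 24 (oxirane oxygen cis to the C2 arm) | C/C(CO[Si](C)(C)C(C)(C)C)=C1\CC[C@]2(OC2)[C@@](C)(CC/C=C(\C)CC/C=C(\C)C[C@H](O[Si](CC)(CC)CC)C=C(C)C)[C@@H]1CCCO[Si](C)(C)C(C)(C)C
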